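**Retrosynthetic overview**

1. Vismiaphenone E (17) is 6-(4-hydroxybenzoyl)-5,7-dihydroxy-8-prenyl-2,2-dimethyl-2H-chromene; the last operation only removes two acetyl groups (from the oxygens flanking the ketone) and one allyl group (from the ring B oxygen).
2. Ring C (the pyran) is disconnected at its O–CMe2 bond. It is closed by a thermal cascade of an aryl 1,1-dimethylpropargyl ether: propargyl Claisen shift, enolization, [1,5] hydrogen shift, oxa-6π electrocyclization. One operation moves the C5 unit from oxygen to carbon and then closes the ring on that same oxygen.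
3. Enabling feature: in ring A the ether oxygen O4 (para to the aroyl-bearing C1) lies between C3, blocked by the prenyl group, and C5, the only free ring carbon. The oxygens O2 and O6 that flank C1 are acetylated, so O4 is the only oxygen next to C5 that has a hydrogen to shift, and only one oxatriene can form.
4. The precursor comes from O4-selective propargylation and acetylation of the 3-prenyl benzophenone. That compound comes from C-prenylation of the Houben–Hoesch product of phloroglucinol (ring A) and 4-(allyloxy)benzonitrile (ring B).
5. Ring order: rings A and B are bought and joined through the ketone in step 2; ring C is formed in step 5.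

Key step: step 5

Remark: ring A is the phloroglucinol-derived ring (C1 bears the aroyl group, C3 the prenyl group, C5 is the free carbon that becomes C4a; O2, O4, O6 are its oxygens), ring B the para-oxygenated phenyl ring, ring C the pyran. Prenyl = 3-methylbut-2-en-1-yl, allyl = prop-2-en-1-yl. Compounds 1, 2, 4, 7, 9 and 10 are taken as bought. The target has no stereocenter, so no step has to set configuration.

**Route**

Step 1
Reactants: 1 4-hydroxybenzonitrile; 2 allyl bromide
Product: 3 4-(allyloxy)benzonitrile
Conditions: K2CO3, acetone, 56 °C
Reagents that add atoms: allyl bromide (2), C=CCBr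
Why: Williamson ether synthesis (SN2 of the phenoxide on allyl bromide); the allyl group masks the ring B oxygen so that all later alkylations can only occur on ring A, and it should survive every step up to its release by zerovalent palladium at the end.

Step 2
Reactants: 3 4-(allyloxy)benzonitrile; 4 phloroglucinol
Product: 6 [4-(allyloxy)phenyl](2,4,6-trihydroxyphenyl)methanone, via ketiminium chloride 5 (not isolated)
Conditions: ZnCl2, HCl (g), Et2O, 0 °C; then H2O, 100 °C
Reagents that add atoms: water, O; hydrogen chloride, Cl (chloride counter-ion of 5 only)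
Why: Houben–Hoesch acylation: the nitrile, activated by HCl and ZnCl2, is attacked by a ring carbon of phloroglucinol (all three are equivalent, and the ketiminium salt 5 that separates is deactivated toward a second acylation), and hydrolysis of 5 gives the ketone, while the allyl aryl ether should be inert to anhydrous HCl at 0 °C and to hot dilute acid.

Step 3
Reactants: 6 [4-(allyloxy)phenyl](2,4,6-trihydroxyphenyl)methanone; 7 prenyl bromide
Product: 8 [4-(allyloxy)phenyl][2,4,6-trihydroxy-3-(3-methylbut-2-en-1-yl)phenyl]methanone
Conditions: 10% aq. KOH, 0 °C, limiting 7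
Reagents that add atoms: prenyl bromide (7), CC(C)=CCBr
Why: C-alkylation of an acylphloroglucinol polyanion with an allylic bromide in water (solvation of the phenoxide oxygens favours attack through carbon); C3 and C5 are equivalent, so mono-alkylation gives a single constitutional isomer, and ring B has no free hydroxyl to compete.

Step 4
Reactants: 8 [4-(allyloxy)phenyl][2,4,6-trihydroxy-3-(3-methylbut-2-en-1-yl)phenyl]methanone; 9 3-chloro-3-methylbut-1-yne; 10 acetic anhydride
Product: 12 2-[4-(allyloxy)benzoyl]-5-(2-methylbut-3-yn-2-yloxy)-4-(3-methylbut-2-en-1-yl)-1,3-phenylene diacetate, via propargyl ether diol 11 (not isolated)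
Conditions: K2CO3, KI, CuI (cat.), acetone, 50 °C, argon; then Ac2O, DMAP (cat.), rt
Reagents that add atoms: 3-chloro-3-methylbut-1-yne (9), C#CC(C)(C)Cl; acetic anhydride (10), CC(=O)OC(C)=O
Why: Copper-assisted O-alkylation of a phenoxide with a tertiary propargylic chloride should occur at O4, the most acidic and unencumbered hydroxyl (O2–H and O6–H flank the benzophenone carbonyl, are hydrogen-bonded to it in turn and are hindered), and the DMAP-catalysed O-acetylation that follows in the same flask removes the only hydrogens that could compete with O4–H in the hydrogen shift of step 5.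

Step 5
Reactants: 12 2-[4-(allyloxy)benzoyl]-5-(2-methylbut-3-yn-2-yloxy)-4-(3-methylbut-2-en-1-yl)-1,3-phenylene diacetate
Product: 16 6-[4-(allyloxy)benzoyl]-2,2-dimethyl-8-(3-methylbut-2-en-1-yl)-2H-chromene-5,7-diyl diacetate, via allenyl dienone 13 (not isolated), via allenyl phenol 14 (not isolated), via oxatriene 15 (not isolated)
Conditions: o-xylene, 140 °C, argon
Reagents that add atoms: none
Why: The aryl 1,1-dimethylpropargyl ether undergoes an aromatic propargyl Claisen rearrangement ([3,3] shift of the C5 unit from O4 to C5 of ring A) to allenyl dienone 13, which enolizes to allenyl phenol 14; a [1,5] hydrogen shift from O4–H to the central allene carbon gives the Z-configured oxatriene (ortho-quinone methide) 15, which closes by thermal oxa-6π electrocyclization, forming the O4–CMe2 bond and restoring the aromaticity of ring A. The closest known reaction type is the thermal conversion of aryl 1,1-dimethylpropargyl ethers into 2,2-dimethyl-2H-chromenes. Ring C is the only ring closed, by a six-electron disrotatory electrocyclization of a 1-oxatriene that gives the six-membered pyran. The product has no stereocenter: the sp3 carbon of 13 is lost on enolization, and the geometry of the exocyclic double bond of 15, set by the cyclic transition state of the hydrogen shift, places the dimethylvinyl terminus next to the carbonyl oxygen as the closure demands. Two selectivities are needed: the carbon–carbon bond must form at C5, secured because C3 carries the prenyl group (a shift to C3 gives a dienone that cannot enolize and returns), and the ring must close on O4 and not on O6, secured because O6 and O2 are acetylated, so that O4–H is the only hydrogen available for the [1,5] shift and 15 is the only oxatriene that can form. The allyl ether of ring B needs a distinctly higher temperature for its own Claisen rearrangement, and the acetates are inert in a neutral hydrocarbon solvent.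

Step 6
Reactants: 16 6-[4-(allyloxy)benzoyl]-2,2-dimethyl-8-(3-methylbut-2-en-1-yl)-2H-chromene-5,7-diyl diacetate
Product: 17 Vismiaphenone E
Conditions: Pd(PPh3)4 (cat.), pyrrolidine (excess), THF, rt, argon
Reagents that add atoms: none
Why: Aminolysis of the two aryl acetates by pyrrolidine and Tsuji–Trost-type deallylation (zerovalent palladium ionizes the unhindered allyl aryl ether to a π-allyl complex that pyrrolidine captures) should release the three phenols under mild conditions that leave the prenyl group and the hindered tertiary allylic ether of ring C untouched.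

**Compound list**

1 | 4-hydroxybenzonitrile | N#Cc1ccc(O)cc1 | starting material
2 | allyl bromide (3-bromoprop-1-ene) | C=CCBr | starting material
3 | 4-(allyloxy)benzonitrile | C=CCOc1ccc(C#N)cc1 | intermediate
4 | phloroglucinol (benzene-1,3,5-triol) | Oc1cc(O)cc(O)c1 | starting material
5 | [4-(allyloxy)phenyl](2,4,6-trihydroxyphenyl)methaniminium chloride | C=CCOc1ccc(C(=[NH2+])c2c(O)cc(O)cc2O)cc1.[Cl-] | intermediate
6 | [4-(allyloxy)phenyl](2,4,6-trihydroxyphenyl)methanone | C=CCOc1ccc(C(=O)c2c(O)cc(O)cc2O)cc1 | intermediate
7 | prenyl bromide (1-bromo-3-methylbut-2-ene) | CC(C)=CCBr | starting material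
8 | [4-(allyloxy)phenyl][2,4,6-trihydroxy-3-(3-methylbut-2-en-1-yl)phenyl]methanone | C=CCOc1ccc(C(=O)c2c(O)cc(O)c(CC=C(C)C)c2O)cc1 | intermediate
9 | 3-chloro-3-methylbut-1-yne | C#CC(C)(C)Cl | starting material
10 | acetic anhydride | CC(=O)OC(C)=O | starting material
11 | [4-(allyloxy)phenyl][2,6-dihydroxy-4-(2-methylbut-3-yn-2-yloxy)-3-(3-methylbut-2-en-1-yl)phenyl]methanone (propargyl ether diol) | C=CCOc1ccc(C(=O)c2c(O)cc(OC(C)(C)C#C)c(CC=C(C)C)c2O)cc1 | intermediate
12 | 2-[4-(allyloxy)benzoyl]-5-(2-methylbut-3-yn-2-yloxy)-4-(3-methylbut-2-en-1-yl)-1,3-phenylene diacetate | C=CCOc1ccc(C(=O)c2c(OC(C)=O)cc(OC(C)(C)C#C)c(CC=C(C)C)c2OC(C)=O)cc1 | intermediate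
13 | allenyl dienone: 2-[4-(allyloxy)benzoyl]-4-(3-methylbuta-1,2-dien-1-yl)-6-(3-methylbut-2-en-1-yl)-5-oxocyclohexa-1,6-diene-1,3-diyl diacetate, racemic at the allenyl-bearing sp3 carbon, transient | C=CCOc1ccc(C(=O)C2=C(OC(C)=O)C(C=C=C(C)C)C(=O)C(CC=C(C)C)=C2OC(C)=O)cc1 | intermediate
14 | allenyl phenol: 2-[4-(allyloxy)benzoyl]-5-hydroxy-4-(3-methylbuta-1,2-dien-1-yl)-6-(3-methylbut-2-en-1-yl)-1,3-phenylene diacetate | C=CCOc1ccc(C(=O)c2c(OC(C)=O)c(C=C=C(C)C)c(O)c(CC=C(C)C)c2OC(C)=O)cc1 | intermediate
15 | oxatriene (ortho-quinone methide): cyclohexadienone with exocyclic (Z)-3-methylbut-2-enylidene next to the ring carbonyl, prenyl on the other side of the carbonyl, the two acetoxy groups flanking the aroyl-bearing carbon | CC(C)=C/C=C1\C(=O)C(CC=C(C)C)=C(OC(C)=O)C(C(=O)c2ccc(OCC=C)cc2)=C1OC(C)=O | intermediate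
16 | 6-[4-(allyloxy)benzoyl]-2,2-dimethyl-8-(3-methylbut-2-en-1-yl)-2H-chromene-5,7-diyl diacetate | CC(C)=CCc1c(OC(C)=O)c(C(=O)c2ccc(OCC=C)cc2)c(OC(C)=O)c2c1OC(C)(C)C=C2 | intermediate
17 | Vismiaphenone E, [5,7-dihydroxy-2,2-dimethyl-8-(3-methylbut-2-en-1-yl)-2H-chromen-6-yl](4-hydroxyphenyl)methanone | CC(C)=CCc1c(O)c(C(=O)c2ccc(O)cc2)c(O)c2c1OC(C)(C)C=C2 | target

**Step count**

Total steps: 6. Longest linear sequence: 6 (1 → 3 → 6 → 8 → 12 → 16 → 17).

**Steps most likely to fail, with fallbacks**

Step 3 (C-prenylation). Alkylation may run on to the second ring carbon, to oxygen, or to a dearomatized gem-dialkyl compound, so that mono-C-prenylation becomes a minor pathway. The fallback delivers the prenyl group through O4 instead of by direct C-alkylation. It sets out from 6: O4-selective alkylation with 9 (K2CO3, KI, CuI cat., acetone, 50 °C) should give [4-(allyloxy)phenyl][2,6-dihydroxy-4-(2-methylbut-3-yn-2-yloxy)phenyl]methanone F1. Semihydrogenation of the alkyne (H2, Pd/CaCO3 poisoned with Pb(OAc)2, quinoline, EtOAc, stopped after one equivalent so that the ring B allyl group is kept) should give [4-(allyloxy)phenyl][2,6-dihydroxy-4-(2-methylbut-3-en-2-yloxy)phenyl]methanone F2. Aromatic Claisen rearrangement of this 1,1-dimethylallyl ether (toluene, 110 °C) moves the C5 unit with allylic inversion to the ortho carbon (C3 and C5 are equivalent) and, after enolization, comes back to the route at 8.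

Step 5 (key step). Because the acetylated, acyl-substituted ring A is electron-poor, the [3,3] shift may be slow enough for fragmentation of the tertiary propargylic ether (loss of the C5 unit) or thermal decomposition to compete. The fallback builds ring C by carbon–carbon bond formation first. It sets out from 8: formal [3+3] annulation with 3-methylbut-2-enal (ethylenediammonium diacetate cat., toluene, 110 °C; condensation at C5 followed by ring closure on oxygen) should give [4-(allyloxy)phenyl][5,7-dihydroxy-2,2-dimethyl-8-(3-methylbut-2-en-1-yl)-2H-chromen-6-yl]methanone F3. Closure on O6 can compete here, so the isomeric chromene would have to be removed by chromatography. Removal of the allyl group under the conditions of step 6 comes back at 17.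

Step 2 (Houben–Hoesch acylation). HCl may add to or cleave the allyl ether, and the donor-substituted nitrile may acylate sluggishly. The fallback forms the ketone by an organolithium addition. It sets out from 4: O-alkylation with chloromethyl methyl ether (NaH, DMF, 0 °C) should give 1,3,5-tris(methoxymethoxy)benzene F4. Lithiation between two of the acetal oxygens (n-BuLi, THF, 0 °C) should give [2,4,6-tris(methoxymethoxy)phenyl]lithium F5. Addition to nitrile 3 should give the lithium ketimide of [4-(allyloxy)phenyl][2,4,6-tris(methoxymethoxy)phenyl]methanone F6. Aqueous HCl in MeOH at 50 °C hydrolyzes the imine and cleaves the three acetals, coming back at 6.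

Further compounds
F1 | step 3 | [4-(allyloxy)phenyl][2,6-dihydroxy-4-(2-methylbut-3-yn-2-yloxy)phenyl]methanone | C=CCOc1ccc(C(=O)c2c(O)cc(OC(C)(C)C#C)cc2O)cc1
F2 | step 3 | [4-(allyloxy)phenyl][2,6-dihydroxy-4-(2-methylbut-3-en-2-yloxy)phenyl]methanone | C=CCOc1ccc(C(=O)c2c(O)cc(OC(C)(C)C=C)cc2O)cc1
F3 | step 5 | [4-(allyloxy)phenyl][5,7-dihydroxy-2,2-dimethyl-8-(3-methylbut-2-en-1-yl)-2H-chromen-6-yl]methanone | CC(C)=CCc1c(O)c(C(=O)c2ccc(OCC=C)cc2)c(O)c2c1OC(C)(C)C=C2
F4 | step 2 | 1,3,5-tris(methoxymethoxy)benzene | COCOc1cc(OCOC)cc(OCOC)c1
F5 | step 2 | [2,4,6-tris(methoxymethoxy)phenyl]lithium | [Li]c1c(OCOC)cc(OCOC)cc1OCOC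
F6 | step 2 | lithium ketimide of [4-(allyloxy)phenyl][2,4,6-tris(methoxymethoxy)phenyl]methanone | C=CCOc1ccc(C(=N[Li])c2c(OCOC)cc(OCOC)cc2OCOC)cc1
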